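**Strategy.** The C8 side chain (carbons C1''–C9'', counted outward from ring A) is read as a reduced chalcone: C3'', which carries a 4-hydroxyphenyl ring, lies β to the carbinol carbon C1''. At the ketone level, C1''(=O)–C2''=C3'' is an aryl enone. The C3''–C4'' bond is therefore made by a rhodium-catalysed asymmetric 1,4-addition of the complete (E)-alkenylboronate arm, which joins both halves and sets C3'' in one operation. In the precursor, ring C is still a flat chromone. It should tolerate the alkenylation and the reagent-controlled C1'' reduction, and only afterwards receives its 4-hydroxyphenyl group and the C2 stereocentre by a second catalytic conjugate addition.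

Key step: step 9

Remark (abbreviations): TIPS = triisopropylsilyl, TES = triethylsilyl, TBS = tert-butyldimethylsilyl; ring A is the benzo ring and ring C the pyranone ring.

Remark (assumption): the sense of induction of each chiral catalyst or reagent is assigned by analogy with its accepted stereochemical model; if a model substrate showed the opposite sense, the antipodal ligand or reagent would be used.

**Fragment 1 (enone 8)**

Step 1
Reactants: 1 2',6'-dihydroxy-4'-methoxyacetophenone; 2 3-chloropropanoic acid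
Product: 4 8-acetyl-7-hydroxy-5-methoxychroman-4-one, via chloroketone 3 (not isolated)
Conditions: CF3SO3H, 80 °C; then 2 M NaOH (aq), 0 °C → rt; aq. HCl
Reagents that add atoms: none
Why: Friedel–Crafts acylation can only occur at the one kind of free ring position (C3 and C5 are equivalent and meta to the acetyl group), so the substitution pattern is unambiguous; the 3-chloropropanoyl ketone is then closed by its only ortho phenol (the hydroxyl between the two acyl groups) by intramolecular Williamson etherification to the chroman-4-one.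

Step 2
Reactants: 4 8-acetyl-7-hydroxy-5-methoxychroman-4-one
Product: 5 8-acetyl-7-hydroxy-5-methoxy-4H-chromen-4-one
Conditions: Pd(OCOCF3)2 (5 mol%), DMSO (10 mol%), O2 (1 atm), AcOH, 80 °C
Reagents that add atoms: none
Why: Palladium-catalysed aerobic α,β-dehydrogenation of the cyclic ketone (palladium enolate at C3, β-hydride elimination from C2) should give the chromone, while the methyl ketone has no β-hydrogen and cannot react.

Step 3
Reactants: 5 8-acetyl-7-hydroxy-5-methoxy-4H-chromen-4-one; 6 4-hydroxybenzaldehyde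
Product: 7 7-hydroxy-8-[(2E)-3-(4-hydroxyphenyl)prop-2-enoyl]-5-methoxy-4H-chromen-4-one
Conditions: BF3·OEt2 (0.5 equiv), 1,4-dioxane, rt
Reagents that add atoms: none
Why: Lewis acid-promoted Claisen–Schmidt condensation, in which the acetyl methyl group is the only enolisable position (the chromone has no α-CH2), the acidic medium spares the base-labile pyranone, and dehydration should give the conjugated (E)-enone.

Step 4
Reactants: 7 7-hydroxy-8-[(2E)-3-(4-hydroxyphenyl)prop-2-enoyl]-5-methoxy-4H-chromen-4-one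
Product: 8 5-methoxy-7-(triisopropylsilyloxy)-8-[(2E)-3-(4-triisopropylsilyloxyphenyl)prop-2-enoyl]-4H-chromen-4-one
Conditions: TIPSOTf (2.5 equiv), 2,6-lutidine, CH2Cl2, 0 °C → rt
Reagents that add atoms: triisopropylsilyl trifluoromethanesulfonate, CC(C)[Si](OS(=O)(=O)C(F)(F)F)(C(C)C)C(C)C
Why: A silyl triflate with a hindered pyridine base should silylate both phenols, including the hydrogen-bonded 7-OH, so that no phenoxide can quench the hydroxorhodium catalyst or add to the enone in step 9.

**Fragment 2 (alkenylboronate 16)**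

Step 5
Reactants: 9 4-(3-hydroxypropyl)phenol
Product: 10 3-[4-(triisopropylsilyloxy)phenyl]propan-1-ol
Conditions: NaH (1.05 equiv), THF, 0 °C; TIPSCl (1.05 equiv), 0 °C → rt
Reagents that add atoms: chlorotriisopropylsilane, CC(C)[Si](Cl)(C(C)C)C(C)C
Why: One equivalent of NaH forms only the phenoxide (the alcohol is about six pKa units less acidic), and this alone is silylated by the chlorosilane.

Step 6
Reactants: 10 3-[4-(triisopropylsilyloxy)phenyl]propan-1-ol; 11 allyl acetate
Product: 13 (3S)-1-[4-(triisopropylsilyloxy)phenyl]hex-5-en-3-ol, via aldehyde 12 (not isolated)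
Conditions: [Ir(cod)Cl]2 (2.5 mol%), (R)-Cl,MeO-BIPHEP (5 mol%), 4-chloro-3-nitrobenzoic acid (10 mol%), Cs2CO3 (20 mol%), THF, 100 °C (sealed tube)
Reagents that add atoms: none
Why: Krische transfer-hydrogenative carbonyl allylation, in which the alcohol is dehydrogenated to aldehyde 12 and the cyclometallated π-allyliridium benzoate allylates its Re face under control of the (R)-bisphosphine, which should set the (S)-carbinol without a separate oxidation.

Step 7
Reactants: 13 (3S)-1-[4-(triisopropylsilyloxy)phenyl]hex-5-en-3-ol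
Product: 14 triethyl{[(3S)-1-(4-triisopropylsilyloxyphenyl)hex-5-en-3-yl]oxy}silane
Conditions: TESCl, imidazole, CH2Cl2, 0 °C → rt
Reagents that add atoms: chlorotriethylsilane, CC[Si](Cl)(CC)CC
Why: Standard silylation of the secondary alcohol; the TES ether keeps the hydroxyl from consuming the chloroborane in step 10 and is removed with the aryl silyl ethers at the end.

Step 8
Reactants: 14 triethyl{[(3S)-1-(4-triisopropylsilyloxyphenyl)hex-5-en-3-yl]oxy}silane; 15 vinylboronic acid pinacol ester
Product: 16 2-[(1E,4S)-4-(triethylsilyloxy)-6-(4-triisopropylsilyloxyphenyl)hex-1-en-1-yl]-4,4,5,5-tetramethyl-1,3,2-dioxaborolane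
Conditions: second-generation Grubbs catalyst RuCl2(H2IMes)(PCy3)(=CHPh) (5 mol%), CH2Cl2, 40 °C
Reagents that add atoms: none
Why: Olefin cross-metathesis of a terminal alkene with the vinylboronate, which should be E-selective because of the bulky boronate group.

**Fragment union and completion**

Step 9
Reactants: 8 5-methoxy-7-(triisopropylsilyloxy)-8-[(2E)-3-(4-triisopropylsilyloxyphenyl)prop-2-enoyl]-4H-chromen-4-one; 16 2-[(1E,4S)-4-(triethylsilyloxy)-6-(4-triisopropylsilyloxyphenyl)hex-1-en-1-yl]-4,4,5,5-tetramethyl-1,3,2-dioxaborolane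
Product: 17 8-[(3R,4E,7S)-7-(triethylsilyloxy)-3,9-bis(4-triisopropylsilyloxyphenyl)non-4-enoyl]-5-methoxy-7-(triisopropylsilyloxy)-4H-chromen-4-one
Conditions: [Rh(OH)((S,S)-Ph-bod*)]2 (3 mol%; Ph-bod* = 2,5-diphenylbicyclo[2.2.2]octa-2,5-diene), 16 (1.2 equiv), 1,4-dioxane/H2O (10:1), 40 °C
Reagents that add atoms: none
Why: Hayashi–Miyaura asymmetric 1,4-addition: the alkenyl group is transmetallated from boron to the hydroxorhodium–diene complex, the alkenylrhodium inserts the C2''=C3'' bond of the aryl enone to give an oxa-π-allylrhodium enolate, and water protonates it and regenerates Rh–OH. The closest known reaction type is the rhodium/chiral diene-catalysed addition of (E)-alkenylboron reagents to acyclic (E)-β-aryl enones (chalcones). No ring is closed. The new C3'' stereocentre is set by the catalyst alone: the C2-symmetric (S,S)-diene should direct the alkenyl group to the Si face of C3'' (3''R), the remote C7'' centre is a spectator, and the E geometry of the alkenyl group is transferred with retention. The step needs chemoselectivity for the acyclic enone over the chromone C2=C3 bond, which is expected because the chromone is a cross-conjugated vinylogous ester and a much poorer acceptor at 40 °C with only 1.2 equiv of 16; it also needs both phenols silylated so that no phenoxide deactivates or closes onto the enone. Ring C carries no stereocentre at this stage, so nothing can epimerise under the mildly basic aqueous conditions.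

Step 10
Reactants: 17 8-[(3R,4E,7S)-7-(triethylsilyloxy)-3,9-bis(4-triisopropylsilyloxyphenyl)non-4-enoyl]-5-methoxy-7-(triisopropylsilyloxy)-4H-chromen-4-one
Product: 18 8-[(1S,3R,4E,7S)-1-hydroxy-7-(triethylsilyloxy)-3,9-bis(4-triisopropylsilyloxyphenyl)non-4-en-1-yl]-5-methoxy-7-(triisopropylsilyloxy)-4H-chromen-4-one
Conditions: (−)-B-chlorodiisopinocampheylborane ((−)-DIP-Cl, 2.5 equiv), THF, −25 → 0 °C; then CH3CHO, rt; aq. NaHCO3
Reagents that add atoms: none
Why: Asymmetric reduction with DIP-Cl, in which hydride is transferred from an isopinocampheyl group through a boat-like six-membered transition state with the twisted, doubly ortho-substituted aryl group as the large substituent, so that the (−)-reagent should attack the Re face and give the (1''S)-alcohol under reagent control; the vinylogous-ester carbonyl of the chromone is not expected to be reduced, and the reagent has no B–H bond that could hydroborate the alkene.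

Step 11
Reactants: 18 8-[(1S,3R,4E,7S)-1-hydroxy-7-(triethylsilyloxy)-3,9-bis(4-triisopropylsilyloxyphenyl)non-4-en-1-yl]-5-methoxy-7-(triisopropylsilyloxy)-4H-chromen-4-one; 19 4-(tert-butyldimethylsilyloxy)phenylboronic acid
Product: 20 (2S)-2-(4-tert-butyldimethylsilyloxyphenyl)-8-[(1S,3R,4E,7S)-1-hydroxy-7-(triethylsilyloxy)-3,9-bis(4-triisopropylsilyloxyphenyl)non-4-en-1-yl]-5-methoxy-7-(triisopropylsilyloxy)chroman-4-one
Conditions: [Rh(OH)(cod)]2 (2.5 mol%), (S)-MeO-F12-BIPHEP [(S)-6,6'-dimethoxy-2,2'-bis{bis(3,4,5-trifluorophenyl)phosphino}biphenyl, 5.5 mol%], 19 (3 equiv), toluene/H2O (10:1), 30 °C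
Reagents that add atoms: none
Why: Hayashi–Miyaura-type asymmetric 1,4-addition of an arylboronic acid to a chromone, where the electron-poor biaryl bisphosphine should make insertion fast enough at 30 °C that the flavanone formed is not ring-opened, and the (S)-ligand should deliver the aryl group to the Re face of C2 to give the (2S)-flavanone by catalyst control.

Step 12
Reactants: 20 (2S)-2-(4-tert-butyldimethylsilyloxyphenyl)-8-[(1S,3R,4E,7S)-1-hydroxy-7-(triethylsilyloxy)-3,9-bis(4-triisopropylsilyloxyphenyl)non-4-en-1-yl]-5-methoxy-7-(triisopropylsilyloxy)chroman-4-one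
Product: 21 (2S)-8-[(1S,3R,4E,7S)-1,7-dihydroxy-3,9-bis(4-hydroxyphenyl)non-4-en-1-yl]-7-hydroxy-2-(4-hydroxyphenyl)-5-methoxychroman-4-one (CNP0415883.1)
Conditions: TBAF (7 equiv), AcOH (7 equiv), THF, 0 °C → rt
Reagents that add atoms: none
Why: Fluoride buffered with acetic acid should cleave the four aryl silyl ethers and the TES ether at near-neutral pH, which avoids base-induced ring opening (C2 epimerisation) of the flavanone and acid-induced ionisation of the electron-rich benzylic alcohol at C1''.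

**Compound list**

1 | 2',6'-dihydroxy-4'-methoxyacetophenone | CC(=O)c1c(O)cc(OC)cc1O | starting material
2 | 3-chloropropanoic acid | OC(=O)CCCl | starting material
3 | 1-(3-acetyl-2,4-dihydroxy-6-methoxyphenyl)-3-chloropropan-1-one | CC(=O)c1c(O)cc(OC)c(C(=O)CCCl)c1O | intermediate (not isolated)
4 | 8-acetyl-7-hydroxy-5-methoxychroman-4-one | CC(=O)c1c(O)cc(OC)c2c1OCCC2=O | intermediate
5 | 8-acetyl-7-hydroxy-5-methoxy-4H-chromen-4-one | CC(=O)c1c(O)cc(OC)c2c1OC=CC2=O | intermediate
6 | 4-hydroxybenzaldehyde | O=Cc1ccc(O)cc1 | starting material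
7 | 7-hydroxy-8-[(2E)-3-(4-hydroxyphenyl)prop-2-enoyl]-5-methoxy-4H-chromen-4-one | COc1cc(O)c(C(=O)/C=C/c2ccc(O)cc2)c2c1C(=O)C=CO2 | intermediate
8 | 5-methoxy-7-(triisopropylsilyloxy)-8-[(2E)-3-(4-triisopropylsilyloxyphenyl)prop-2-enoyl]-4H-chromen-4-one | COc1cc(O[Si](C(C)C)(C(C)C)C(C)C)c(C(=O)/C=C/c2ccc(O[Si](C(C)C)(C(C)C)C(C)C)cc2)c2c1C(=O)C=CO2 | intermediate
9 | 4-(3-hydroxypropyl)phenol | OCCCc1ccc(O)cc1 | starting material
10 | 3-[4-(triisopropylsilyloxy)phenyl]propan-1-ol | OCCCc1ccc(O[Si](C(C)C)(C(C)C)C(C)C)cc1 | intermediate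
11 | allyl acetate | C=CCOC(C)=O | starting material
12 | 3-[4-(triisopropylsilyloxy)phenyl]propanal | O=CCCc1ccc(O[Si](C(C)C)(C(C)C)C(C)C)cc1 | intermediate (not isolated)
13 | (3S)-1-[4-(triisopropylsilyloxy)phenyl]hex-5-en-3-ol | C=CC[C@@H](O)CCc1ccc(O[Si](C(C)C)(C(C)C)C(C)C)cc1 | intermediate
14 | triethyl{[(3S)-1-(4-triisopropylsilyloxyphenyl)hex-5-en-3-yl]oxy}silane | C=CC[C@@H](O[Si](CC)(CC)CC)CCc1ccc(O[Si](C(C)C)(C(C)C)C(C)C)cc1 | intermediate
15 | vinylboronic acid pinacol ester | C=CB1OC(C)(C)C(C)(C)O1 | starting material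
16 | 2-[(1E,4S)-4-(triethylsilyloxy)-6-(4-triisopropylsilyloxyphenyl)hex-1-en-1-yl]-4,4,5,5-tetramethyl-1,3,2-dioxaborolane | CC1(C)OB(/C=C/C[C@@H](O[Si](CC)(CC)CC)CCc2ccc(O[Si](C(C)C)(C(C)C)C(C)C)cc2)OC1(C)C | intermediate
17 | 8-[(3R,4E,7S)-7-(triethylsilyloxy)-3,9-bis(4-triisopropylsilyloxyphenyl)non-4-enoyl]-5-methoxy-7-(triisopropylsilyloxy)-4H-chromen-4-one | COc1cc(O[Si](C(C)C)(C(C)C)C(C)C)c(C(=O)C[C@H](/C=C/C[C@@H](O[Si](CC)(CC)CC)CCc2ccc(O[Si](C(C)C)(C(C)C)C(C)C)cc2)c2ccc(O[Si](C(C)C)(C(C)C)C(C)C)cc2)c2c1C(=O)C=CO2 | intermediate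
18 | 8-[(1S,3R,4E,7S)-1-hydroxy-7-(triethylsilyloxy)-3,9-bis(4-triisopropylsilyloxyphenyl)non-4-en-1-yl]-5-methoxy-7-(triisopropylsilyloxy)-4H-chromen-4-one | COc1cc(O[Si](C(C)C)(C(C)C)C(C)C)c([C@@H](O)C[C@H](/C=C/C[C@@H](O[Si](CC)(CC)CC)CCc2ccc(O[Si](C(C)C)(C(C)C)C(C)C)cc2)c2ccc(O[Si](C(C)C)(C(C)C)C(C)C)cc2)c2c1C(=O)C=CO2 | intermediate
19 | 4-(tert-butyldimethylsilyloxy)phenylboronic acid | CC(C)(C)[Si](C)(C)Oc1ccc(B(O)O)cc1 | starting material
20 | (2S)-2-(4-tert-butyldimethylsilyloxyphenyl)-8-[(1S,3R,4E,7S)-1-hydroxy-7-(triethylsilyloxy)-3,9-bis(4-triisopropylsilyloxyphenyl)non-4-en-1-yl]-5-methoxy-7-(triisopropylsilyloxy)chroman-4-one | COc1cc(O[Si](C(C)C)(C(C)C)C(C)C)c([C@@H](O)C[C@H](/C=C/C[C@@H](O[Si](CC)(CC)CC)CCc2ccc(O[Si](C(C)C)(C(C)C)C(C)C)cc2)c2ccc(O[Si](C(C)C)(C(C)C)C(C)C)cc2)c2c1C(=O)C[C@@H](c1ccc(O[Si](C)(C)C(C)(C)C)cc1)O2 | intermediate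
21 | (2S)-8-[(1S,3R,4E,7S)-1,7-dihydroxy-3,9-bis(4-hydroxyphenyl)non-4-en-1-yl]-7-hydroxy-2-(4-hydroxyphenyl)-5-methoxychroman-4-one | COc1cc(O)c([C@@H](O)C[C@H](/C=C/C[C@@H](O)CCc2ccc(O)cc2)c2ccc(O)cc2)c2c1C(=O)C[C@@H](c1ccc(O)cc1)O2 | target

**Step count and risks**

Total step count: 12. Longest linear sequence: 8 steps (steps 1–4 and 9–12, or steps 5–8 and 9–12).

Steps most likely to fail:

1. Step 11 (late chromone arylation). Insertion of the arylrhodium into the electron-rich 5-methoxychromone may be slower than protodeboronation of 19. The free C1'' hydroxyl may add reversibly to C2 or take over the neighbouring silyl group. Facial control may be eroded by the bulky C8 substituent. Fallback, from 18 back to the route at 21: ring C is built by chalcone cyclisation instead. TBAF/AcOH in THF removes the four silyl groups of 18 to give 8-[(1S,3R,4E,7S)-1,7-dihydroxy-3,9-bis(4-hydroxyphenyl)non-4-en-1-yl]-7-hydroxy-5-methoxy-4H-chromen-4-one F1. KOH in aqueous EtOH at 50 °C opens the pyranone by hydroxide addition at C2 and retro-Claisen loss of formate to give 1-{3-[(1S,3R,4E,7S)-1,7-dihydroxy-3,9-bis(4-hydroxyphenyl)non-4-en-1-yl]-2,4-dihydroxy-6-methoxyphenyl}ethan-1-one F2. Claisen–Schmidt condensation of F2 with 4-hydroxybenzaldehyde 6 (KOH, EtOH, rt) gives the 2'-hydroxychalcone (2E)-1-{3-[(1S,3R,4E,7S)-1,7-dihydroxy-3,9-bis(4-hydroxyphenyl)non-4-en-1-yl]-2,4-dihydroxy-6-methoxyphenyl}-3-(4-hydroxyphenyl)prop-2-en-1-one F3. NaOAc in refluxing EtOH closes ring C by oxa-Michael addition of the only ortho phenol. This should give 21 together with its C2 epimer, (2R)-8-[(1S,3R,4E,7S)-1,7-dihydroxy-3,9-bis(4-hydroxyphenyl)non-4-en-1-yl]-7-hydroxy-2-(4-hydroxyphenyl)-5-methoxychroman-4-one F4, to be separated by preparative HPLC.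

2. Step 9 (key alkenylation). Insertion into the hindered, twisted aryl enone may be sluggish, so that protodeboronation of 16 competes, and facial discrimination by the diene may be insufficient. Fallback, from 16 (with 8) back to the route at 17: a metal-free conjugate alkenylboration. NaIO4/NH4OAc in acetone/H2O converts 16 into [(1E,4S)-4-(triethylsilyloxy)-6-(4-triisopropylsilyloxyphenyl)hex-1-en-1-yl]boronic acid F5. F5 is then added to 8 under catalysis by 3,3'-diiodo-BINOL (20 mol%, the enantiomer that directs the alkenyl group to the Si face of C3'') with Mg(OtBu)2 (10 mol%) and 4 Å molecular sieves in toluene at 70 °C. This proceeds through a carbonyl-bound chiral boronate and a six-membered transition state and should give 17.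

3. Step 10 (C1'' reduction). Hydride transfer to the doubly ortho-substituted ketone may be slow, adventitious HCl may strip silyl groups, and the reagent may be mismatched with the C3'' centre, giving poor diastereocontrol. Fallback, from 17 back to the route at 18: reagent control is replaced by separation and recycling. Luche reduction (NaBH4, CeCl3·7H2O, MeOH/THF, −40 °C) should reduce only the C1'' ketone, without facial control, to 18 and its C1'' epimer, 8-[(1R,3R,4E,7S)-1-hydroxy-7-(triethylsilyloxy)-3,9-bis(4-triisopropylsilyloxyphenyl)non-4-en-1-yl]-5-methoxy-7-(triisopropylsilyloxy)-4H-chromen-4-one F6. The two are separated by chromatography, and F6 is oxidised back to 17 with Dess–Martin periodinane and resubmitted.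

**Further compounds**

F1 | step 11 | 8-[(1S,3R,4E,7S)-1,7-dihydroxy-3,9-bis(4-hydroxyphenyl)non-4-en-1-yl]-7-hydroxy-5-methoxy-4H-chromen-4-one | COc1cc(O)c([C@@H](O)C[C@H](/C=C/C[C@@H](O)CCc2ccc(O)cc2)c2ccc(O)cc2)c2c1C(=O)C=CO2
F2 | step 11 | 1-{3-[(1S,3R,4E,7S)-1,7-dihydroxy-3,9-bis(4-hydroxyphenyl)non-4-en-1-yl]-2,4-dihydroxy-6-methoxyphenyl}ethan-1-one | COc1cc(O)c([C@@H](O)C[C@H](/C=C/C[C@@H](O)CCc2ccc(O)cc2)c2ccc(O)cc2)c(O)c1C(C)=O
F3 | step 11 | (2E)-1-{3-[(1S,3R,4E,7S)-1,7-dihydroxy-3,9-bis(4-hydroxyphenyl)non-4-en-1-yl]-2,4-dihydroxy-6-methoxyphenyl}-3-(4-hydroxyphenyl)prop-2-en-1-one | COc1cc(O)c([C@@H](O)C[C@H](/C=C/C[C@@H](O)CCc2ccc(O)cc2)c2ccc(O)cc2)c(O)c1C(=O)/C=C/c1ccc(O)cc1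
F4 | step 11 | (2R)-8-[(1S,3R,4E,7S)-1,7-dihydroxy-3,9-bis(4-hydroxyphenyl)non-4-en-1-yl]-7-hydroxy-2-(4-hydroxyphenyl)-5-methoxychroman-4-one | COc1cc(O)c([C@@H](O)C[C@H](/C=C/C[C@@H](O)CCc2ccc(O)cc2)c2ccc(O)cc2)c2c1C(=O)C[C@H](c1ccc(O)cc1)O2
F5 | step 9 | [(1E,4S)-4-(triethylsilyloxy)-6-(4-triisopropylsilyloxyphenyl)hex-1-en-1-yl]boronic acid | OB(O)/C=C/C[C@@H](O[Si](CC)(CC)CC)CCc1ccc(O[Si](C(C)C)(C(C)C)C(C)C)cc1
F6 | step 10 | 8-[(1R,3R,4E,7S)-1-hydroxy-7-(triethylsilyloxy)-3,9-bis(4-triisopropylsilyloxyphenyl)non-4-en-1-yl]-5-methoxy-7-(triisopropylsilyloxy)-4H-chromen-4-one | COc1cc(O[Si](C(C)C)(C(C)C)C(C)C)c([C@H](O)C[C@H](/C=C/C[C@@H](O[Si](CC)(CC)CC)CCc2ccc(O[Si](C(C)C)(C(C)C)C(C)C)cc2)c2ccc(O[Si](C(C)C)(C(C)C)C(C)C)cc2)c2c1C(=O)C=CO2
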